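Assumption: the target has no stereocentre and no stereogenic double bond, so no enantiocontrol is needed. The side chain is read from the SMILES as unbranched C20 (n-icosyl).

**Retrosynthetic overview**
1. Irisoquin D comes from 2-icosyl-6-methoxy-1,4-benzoquinone by C-H hydroxylation next to the chain. That quinone comes from 3-icosyl-5-methoxyphenol by para-oxygenation, so the oxygens go on after the ring is made, as in sorgoleone-type biosynthesis.
2. 3-Icosyl-5-methoxyphenol comes from a linear C27 tetraketide acid by C2-to-C7 aldol closure, dehydration and loss of CO2, which is the alkylresorcinol-synthase mode.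
3. The tetraketide comes from a C21 "starter" ester and O-methyl triacetic lactone (a masked, already O-methylated triketide). Joining, ring opening, ring closure and decarboxylation all run in one flask.
4. The starter ester comes from a C11 bromo ester and a C10 Grignard reagent by sp3-sp3 coupling.
5. Ring order: only one carbocycle is formed, in step 2, and the pyrone ring is sacrificed in making it.

**Route**

Step 1
Reactants: 1 methyl 11-bromoundecanoate; 2 decylmagnesium bromide
Product: 3 methyl heneicosanoate
Conditions: Li2CuCl4 (3 mol %), NMP (4 equiv), THF, slow addition of 2 (1.3 equiv, 1 M in Et2O), 0 °C to rt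
Reagents that add atoms: none
Why: This is a Kochi-type copper-catalysed sp3-sp3 cross-coupling of a Grignard reagent with a primary bromide, and with NMP present it is much faster than Grignard addition to the methyl ester; no stereocentre is formed.

Step 2
Reactants: 3 methyl heneicosanoate; 4 4-methoxy-6-methyl-2H-pyran-2-one
Product: 9 3-icosyl-5-methoxyphenol, via lithiated pyrone 5 (not isolated), via ketopyrone 6 (not isolated), via open-chain tetraketide acid 7 (not isolated), via O-methylresorcylic acid 8 (not isolated)
Conditions: 4 (2.2 equiv), LDA (2.1 equiv, commercial solution), THF, -78 to -50 °C, 1 h; 3 (1.0 equiv) in THF, -50 to 0 °C; then KOH (12 equiv), MeOH-H2O, reflux; then 6 M HCl to pH 1, reflux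
Reagents that add atoms: none
Why: Proposed new method: this is a one-flask merger of three known reaction types, namely (i) vinylogous Claisen acylation of the thermodynamic C-6 methyl anion 5 by the ester (the slight excess of 4 lets kinetic C-3 lithiation equilibrate, and the second equivalent of 5 takes up the acidic proton of 6), (ii) hydroxide opening of 6 at the lactone carbonyl to the carboxylate of 7, which cannot undergo the competing C6-to-C1 Claisen closure, so C-2 of the beta-methoxyacrylate dienolate adds to the C-7 ketone in a 6-(enolendo)-exo-trig aldol and loss of water aromatises to 8, and (iii) acid-promoted ipso-protonation and decarboxylation of the ortho/para-oxygenated, doubly ortho-substituted acid 8, with the closest known reaction type being the biogenetic-type KOH conversion of 6-acylmethyl-4-methoxy-2-pyrones into resorcylic acid ethers; the oxygen brought in by hydroxide leaves again in CO2, and no stereocentre is formed.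

Step 3
Reactants: 9 3-icosyl-5-methoxyphenol
Product: 10 2-icosyl-6-methoxy-1,4-benzoquinone
Conditions: Co(salen) (salcomine, 10 mol %), O2 (1 atm), DMF-THF 1:1, rt to 40 °C
Reagents that add atoms: dioxygen, O=O
Why: In this cobalt-Schiff-base (salcomine) aerobic phenol oxidation, the Co-superoxo species abstracts the phenolic hydrogen and delivers O2 to the only para carbon of the electron-rich phenoxyl radical, as in the known oxidation of 3-methoxy-5-alkylphenols to primin-type quinones; no stereocentre is formed.

Step 4
Reactants: 10 2-icosyl-6-methoxy-1,4-benzoquinone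
Product: 12 irisoquin D (2-hydroxy-3-icosyl-5-methoxy-1,4-benzoquinone), via epoxyquinone 11 (not isolated)
Conditions: t-BuOOH (5.5 M in decane, 1.1 equiv), CH2Cl2, 0 °C, DBU (2.2 equiv, added last and slowly), 0 °C to rt; 1 M HCl wash
Reagents that add atoms: tert-butyl hydroperoxide, CC(C)(C)OO
Why: Weitz-Scheffer nucleophilic epoxidation occurs at C-5, the only electrophilic CH because C-3 is deactivated by the vinylogous-ester methoxy group, and gives racemic cis-fused 11, whose C-5 proton is then removed by base in an E1cB-type epoxide opening (the menadione oxide to phthiocol reaction type) to the unreactive hydroxyquinone anion, which erases both transient stereocentres.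

**Compound list**
1 | methyl 11-bromoundecanoate | COC(=O)CCCCCCCCCCBr | starting material
2 | decylmagnesium bromide | CCCCCCCCCC[Mg]Br | starting material
3 | methyl heneicosanoate | CCCCCCCCCCCCCCCCCCCCC(=O)OC | intermediate
4 | 4-methoxy-6-methyl-2H-pyran-2-one | CC1=CC(OC)=CC(=O)O1 | starting material
5 | 6-(lithiomethyl)-4-methoxy-2H-pyran-2-one | [Li]CC1=CC(OC)=CC(=O)O1 | intermediate (not isolated)
6 | 4-methoxy-6-(2-oxodocosyl)-2H-pyran-2-one | CCCCCCCCCCCCCCCCCCCCC(=O)CC1=CC(OC)=CC(=O)O1 | intermediate (not isolated)
7 | (2E)-3-methoxy-5,7-dioxoheptacos-2-enoic acid, present as its potassium salts | CCCCCCCCCCCCCCCCCCCCC(=O)CC(=O)C/C(OC)=C\C(=O)O | intermediate (not isolated)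
8 | 4-hydroxy-2-icosyl-6-methoxybenzoic acid | CCCCCCCCCCCCCCCCCCCCC1=CC(O)=CC(OC)=C1C(=O)O | intermediate (not isolated)
9 | 3-icosyl-5-methoxyphenol | CCCCCCCCCCCCCCCCCCCCC1=CC(O)=CC(OC)=C1 | intermediate
10 | 2-icosyl-6-methoxy-1,4-benzoquinone | CCCCCCCCCCCCCCCCCCCCC1=CC(=O)C=C(OC)C1=O | intermediate
11 | rac-1-icosyl-3-methoxy-7-oxabicyclo[4.1.0]hept-3-ene-2,5-dione (cis-fused 5,6-epoxide of 10; one enantiomer drawn) | CCCCCCCCCCCCCCCCCCCC[C@]12O[C@H]1C(=O)C=C(OC)C2=O | intermediate (not isolated)
12 | irisoquin D, 2-hydroxy-3-icosyl-5-methoxy-1,4-benzoquinone (achiral) | CCCCCCCCCCCCCCCCCCCCC1=C(O)C(=O)C=C(OC)C1=O | target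

**Totals**
Total step count: 4. Longest linear sequence: 4 (1 to 3 to 9 to 10 to 12).

**Steps most likely to fail**

Step 2. Self-condensation of 5 with regenerated 4 may outrun the acylation. Hot KOH may also cleave the beta-diketone of 7 by a retro-Claisen reaction. The fallback sets out from 3 and comes back at 9. It replaces the pyrone by an open-chain polyanion and moves O-methylation to after ring formation.
- The trianion of commercial methyl 3,5-dioxohexanoate (excess LDA, THF, 0 °C) is acylated at its terminal carbon by 3 to give methyl 3,5,7-trioxoheptacosanoate F1.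
- Mild aqueous base (pH about 9) closes F1 by the same C2-to-C7 aldol to methyl 2,4-dihydroxy-6-icosylbenzoate F2.
- The 2-OH of F2 is chelated to the ester, so MeI (1 equiv) with K2CO3 in acetone methylates only the 4-OH and gives methyl 2-hydroxy-6-icosyl-4-methoxybenzoate F3.
- KOH in aqueous ethylene glycol saponifies F3 to 2-hydroxy-6-icosyl-4-methoxybenzoic acid F4, which loses CO2 on acidification and heating to give 9.

Step 4. Alkylquinone 10 is base-sensitive because it can tautomerise to a quinone methide, and the epoxide opening may be unclean. The fallback sets out from 10 and comes back at 12. It uses an acid-catalysed conjugate addition in place of a peroxide.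
- Thiele-Winter acetoxylation (Ac2O, cat. H2SO4, rt) adds acetate at the same C-5 and gives 3-icosyl-5-methoxybenzene-1,2,4-triyl triacetate F5.
- K2CO3 in MeOH removes the three acetyl groups to give 3-icosyl-5-methoxybenzene-1,2,4-triol F6. This is the dihydro form of the natural product, and it autoxidises in the air-open basic solution to the anion of 12, which acid releases.

Step 3. The para carbon is flanked on both sides, so ortho coupling of the phenoxyl radical may compete. The fallback sets out from 8 and comes back at 10. Compound 8 is collected by filtration when step 2 is stopped at cold acidification, without the acid reflux. The fallback replaces C-H oxygenation by decarboxylative ipso-hydroxylation. PhI(OAc)2 (2.2 equiv) in MeCN-H2O at 0 °C oxidises the para-hydroxybenzoic acid, water attacks the carboxyl-bearing carbon, and loss of CO2 gives 2-icosyl-6-methoxybenzene-1,4-diol F7. The second equivalent of oxidant then takes F7 to 10.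

**Further compounds**
F1 | step 2 | methyl 3,5,7-trioxoheptacosanoate | CCCCCCCCCCCCCCCCCCCCC(=O)CC(=O)CC(=O)CC(=O)OC
F2 | step 2 | methyl 2,4-dihydroxy-6-icosylbenzoate | CCCCCCCCCCCCCCCCCCCCC1=CC(O)=CC(O)=C1C(=O)OC
F3 | step 2 | methyl 2-hydroxy-6-icosyl-4-methoxybenzoate | CCCCCCCCCCCCCCCCCCCCC1=CC(OC)=CC(O)=C1C(=O)OC
F4 | step 2 | 2-hydroxy-6-icosyl-4-methoxybenzoic acid | CCCCCCCCCCCCCCCCCCCCC1=CC(OC)=CC(O)=C1C(=O)O
F5 | step 4 | 3-icosyl-5-methoxybenzene-1,2,4-triyl triacetate | CCCCCCCCCCCCCCCCCCCCC1=C(OC(C)=O)C(OC(C)=O)=CC(OC)=C1OC(C)=O
F6 | step 4 | 3-icosyl-5-methoxybenzene-1,2,4-triol | CCCCCCCCCCCCCCCCCCCCC1=C(O)C(O)=CC(OC)=C1O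
F7 | step 3 | 2-icosyl-6-methoxybenzene-1,4-diol | CCCCCCCCCCCCCCCCCCCCC1=CC(O)=CC(OC)=C1O
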